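## Retrosynthetic overview

- Last C–C bond: C5 of the butenolide to the allylic CH2, by a new enantioselective γ-allylation of a 2-silyloxyfuran with a C20 allyl carbonate. This sets the only stereocentre; desilylation then gives the target.
- C20 allyl unit: B-alkyl Suzuki coupling of a homoallyl-9-BBN (from a triene) with a (Z)-3-iodoallylic alcohol. The iodide comes from but-2-yne-1,4-diol by trans-hydroalumination/iodination, which fixes the geometry of the hydroxymethyl-bearing alkene.
- Triene: dihydro-β-ionone → terminal alkyne → zirconium-catalysed carboalumination and vinylation, which sets the (E)-methyl alkene.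
- Rings: the cyclohexene ring is bought with dihydro-β-ionone. The butenolide ring is made early from 1,3-dihydroxyacetone (Wittig olefination–lactonisation) and carried as its 2-silyloxyfuran.

The ligand in step 10 is used as the enantiomer that gives (5S).

## Route

Step 1
Reactants: 1 4-(2,6,6-trimethylcyclohex-1-en-1-yl)butan-2-one (dihydro-β-ionone)
Product: 4 2-(but-3-yn-1-yl)-1,3,3-trimethylcyclohex-1-ene, via enol phosphate 2 (not isolated), via lithium acetylide 3 (not isolated)
Conditions: LiN(i-Pr)2 (1.1 equiv), THF, −78 °C; ClP(O)(OEt)2, −78 °C → rt; LiN(i-Pr)2 (2.3 equiv), −78 °C → rt; H2O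
Reagents that add atoms: none
Why: Kinetic deprotonation at the methyl group, O-phosphorylation and base-induced elimination of the enol phosphate (Negishi conversion of a methyl ketone into a terminal alkyne) leave the tetrasubstituted ring alkene untouched.

Step 2
Reactants: 4 2-(but-3-yn-1-yl)-1,3,3-trimethylcyclohex-1-ene
Product: 6 1,3,3-trimethyl-2-[(3E)-3-methylhexa-3,5-dien-1-yl]cyclohex-1-ene, via alkenylalane 5 (not isolated)
Conditions: AlMe3 (2 equiv), Cp2ZrCl2 (0.25 equiv), CH2Cl2, 0 °C → rt; then CH2=CHBr, Pd(PPh3)4 (5 mol%), ZnCl2, THF, rt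
Reagents that add atoms: trimethylaluminium, C[Al](C)C; vinyl bromide, C=CBr
Why: Zirconium-catalysed syn-carboalumination of the terminal alkyne (Negishi) places methyl and aluminium cis with aluminium at the terminus, and the palladium-catalysed coupling of the alkenylalane with vinyl bromide goes with retention, so the trisubstituted alkene is formed essentially pure (E).

Step 3
Reactants: 7 but-2-yne-1,4-diol
Product: 8 4-{[tert-butyl(dimethyl)silyl]oxy}but-2-yn-1-ol
Conditions: TBSCl (1 equiv), imidazole (1.1 equiv), 7 in excess (3 equiv), THF/DMF, 0 °C → rt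
Reagents that add atoms: tert-butyl(chloro)dimethylsilane (TBSCl), CC(C)(C)[Si](C)(C)Cl
Why: Statistical monosilylation of the symmetrical diol used in excess gives the mono-TBS ether, and the water-soluble surplus diol is washed out.

Step 4
Reactants: 8 4-{[tert-butyl(dimethyl)silyl]oxy}but-2-yn-1-ol
Product: 10 (2Z)-4-{[tert-butyl(dimethyl)silyl]oxy}-3-iodobut-2-en-1-ol, via cyclic alkenylalanate 9 (not isolated)
Conditions: NaAlH2(OCH2CH2OMe)2 (1.5 equiv), THF, 0 °C → rt; EtOAc; I2, THF, −78 °C → 0 °C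
Reagents that add atoms: iodine, II
Why: Hydroxyl-directed trans-hydroalumination of the propargylic alcohol delivers hydride to C2 and aluminium to C3 through a five-membered alkoxyalanate, and iodinolysis with retention gives the (Z)-3-iodoallylic alcohol, which fixes the geometry of the later hydroxymethyl-bearing alkene.

Step 5
Reactants: 6 1,3,3-trimethyl-2-[(3E)-3-methylhexa-3,5-dien-1-yl]cyclohex-1-ene; 10 (2Z)-4-{[tert-butyl(dimethyl)silyl]oxy}-3-iodobut-2-en-1-ol
Product: 12 (2E,6E)-3-({[tert-butyl(dimethyl)silyl]oxy}methyl)-7-methyl-9-(2,6,6-trimethylcyclohex-1-en-1-yl)nona-2,6-dien-1-ol, via B-alkyl-9-BBN 11 (not isolated)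
Conditions: 9-BBN-H (1.05 equiv), THF, 0 °C → rt; then 10, PdCl2(dppf) (5 mol%), AsPh3 (10 mol%), Cs2CO3 (3 equiv), DMF/H2O, rt
Reagents that add atoms: none
Why: 9-BBN hydroborates only the terminal vinyl group of the diene at its CH2 terminus (anti-Markovnikov), and the B-alkyl Suzuki–Miyaura coupling replaces iodine with retention of alkene geometry, so both trisubstituted chain alkenes are in place.

Step 6
Reactants: 12 (2E,6E)-3-({[tert-butyl(dimethyl)silyl]oxy}methyl)-7-methyl-9-(2,6,6-trimethylcyclohex-1-en-1-yl)nona-2,6-dien-1-ol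
Product: 13 (2E,6E)-3-({[tert-butyl(dimethyl)silyl]oxy}methyl)-7-methyl-9-(2,6,6-trimethylcyclohex-1-en-1-yl)nona-2,6-dien-1-yl methyl carbonate
Conditions: ClCO2Me, pyridine, DMAP (cat.), CH2Cl2, 0 °C
Reagents that add atoms: methyl chloroformate, COC(=O)Cl
Why: Acylation of the primary allylic alcohol gives a carbonate that ionises readily with zerovalent palladium and releases only CO2 and methoxide.

Step 7
Reactants: 14 1,3-dihydroxypropan-2-one (1,3-dihydroxyacetone, charged as its commercial dimer)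
Product: 16 4-(hydroxymethyl)furan-2(5H)-one, via hydroxy enoate 15 (not isolated)
Conditions: Ph3P=CHCO2Et (1.05 equiv), CH2Cl2, rt, 16 h
Reagents that add atoms: ethyl (triphenyl-λ5-phosphanylidene)acetate, CCOC(=O)C=P(c1ccccc1)(c1ccccc1)c1ccccc1
Why: Wittig olefination of the ketone gives an enoate whose ester is necessarily cis to one of two identical CH2OH arms, so it lactonises spontaneously and forms the butenolide ring.

Step 8
Reactants: 16 4-(hydroxymethyl)furan-2(5H)-one
Product: 17 4-({[tert-butyl(dimethyl)silyl]oxy}methyl)furan-2(5H)-one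
Conditions: TBSCl, imidazole, DMF, 0 °C → rt
Reagents that add atoms: tert-butyl(chloro)dimethylsilane (TBSCl), CC(C)(C)[Si](C)(C)Cl
Why: Standard silylation of the primary alcohol under weakly basic conditions that do not open or isomerise the butenolide.

Step 9
Reactants: 17 4-({[tert-butyl(dimethyl)silyl]oxy}methyl)furan-2(5H)-one
Product: 18 4-({[tert-butyl(dimethyl)silyl]oxy}methyl)-2-{[tri(propan-2-yl)silyl]oxy}furan
Conditions: TIPSOTf (1.1 equiv), Et3N (1.5 equiv), CH2Cl2, 0 °C
Reagents that add atoms: tri(propan-2-yl)silyl trifluoromethanesulfonate (TIPSOTf), CC(C)[Si](OS(=O)(=O)C(F)(F)F)(C(C)C)C(C)C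
Why: O-silylation of the lactone carbonyl followed by loss of the γ-proton (soft enolisation) gives the aromatic 2-silyloxyfuran, a vinylogous nucleophile with its largest HOMO coefficient at C5.

Step 10
Reactants: 13 (2E,6E)-3-({[tert-butyl(dimethyl)silyl]oxy}methyl)-7-methyl-9-(2,6,6-trimethylcyclohex-1-en-1-yl)nona-2,6-dien-1-yl methyl carbonate; 18 4-({[tert-butyl(dimethyl)silyl]oxy}methyl)-2-{[tri(propan-2-yl)silyl]oxy}furan
Product: 19 (5S)-4-({[tert-butyl(dimethyl)silyl]oxy}methyl)-5-[(2E,6E)-3-({[tert-butyl(dimethyl)silyl]oxy}methyl)-7-methyl-9-(2,6,6-trimethylcyclohex-1-en-1-yl)nona-2,6-dien-1-yl]furan-2(5H)-one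
Conditions: Pd2(dba)3·CHCl3 (2.5 mol%), DACH-phenyl Trost ligand (7.5 mol%, whichever enantiomer delivers 19), CH2Cl2, −20 °C
Reagents that add atoms: none
Why: Proposed new method: an enantioselective, C5-selective and linear-selective allylic alkylation of a 5-unsubstituted 2-silyloxyfuran, in which zerovalent palladium ionises the carbonate to a cationic π-allyl complex plus methoxide (after loss of CO2), the neutral silyloxyfuran attacks outer-sphere through C5 at the unsubstituted allyl terminus (so the geometry at the disubstituted terminus is not disturbed), methoxide removes the bulky TIPS group that shields O and C3, and the chiral diphosphine pocket discriminates the two faces of C5 (flanked by the ring oxygen and the CH2OTBS arm) to set (5S) under base-free, cold conditions that should not enolise the product; the closest known reaction types are the Trost asymmetric allylic alkylation of prochiral enolates with prenyl-type carbonates and the racemic silver-promoted C5 alkylation of 2-silyloxyfurans with allylic halides.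

Step 11
Reactants: 19 (5S)-4-({[tert-butyl(dimethyl)silyl]oxy}methyl)-5-[(2E,6E)-3-({[tert-butyl(dimethyl)silyl]oxy}methyl)-7-methyl-9-(2,6,6-trimethylcyclohex-1-en-1-yl)nona-2,6-dien-1-yl]furan-2(5H)-one
Product: 20 (5S)-4-(hydroxymethyl)-5-[(2E,6E)-3-(hydroxymethyl)-7-methyl-9-(2,6,6-trimethylcyclohex-1-en-1-yl)nona-2,6-dien-1-yl]furan-2(5H)-one
Conditions: HF·pyridine, THF/pyridine, 0 °C → rt
Reagents that add atoms: none
Why: Buffered acidic fluoride cleaves both primary TBS ethers (silyl ether deprotection) without base, so the epimerisable C5–H of the butenolide and the acid-sensitive polyene are left alone.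

## Compound list

1 | 4-(2,6,6-trimethylcyclohex-1-en-1-yl)butan-2-one (dihydro-β-ionone) | CC(=O)CCC1=C(C)CCCC1(C)C | starting material
2 | diethyl 4-(2,6,6-trimethylcyclohex-1-en-1-yl)but-1-en-2-yl phosphate | C=C(CCC1=C(C)CCCC1(C)C)OP(=O)(OCC)OCC | intermediate
3 | lithium 4-(2,6,6-trimethylcyclohex-1-en-1-yl)but-1-yn-1-ide | [Li+].[C-]#CCCC1=C(C)CCCC1(C)C | intermediate
4 | 2-(but-3-yn-1-yl)-1,3,3-trimethylcyclohex-1-ene | C#CCCC1=C(C)CCCC1(C)C | intermediate
5 | dimethyl[(1E)-2-methyl-4-(2,6,6-trimethylcyclohex-1-en-1-yl)but-1-en-1-yl]alumane | C[Al](C)/C=C(\C)CCC1=C(C)CCCC1(C)C | intermediate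
6 | 1,3,3-trimethyl-2-[(3E)-3-methylhexa-3,5-dien-1-yl]cyclohex-1-ene | C=C/C=C(\C)CCC1=C(C)CCCC1(C)C | intermediate
7 | but-2-yne-1,4-diol | OCC#CCO | starting material
8 | 4-{[tert-butyl(dimethyl)silyl]oxy}but-2-yn-1-ol | OCC#CCO[Si](C)(C)C(C)(C)C | intermediate
9 | sodium 3-({[tert-butyl(dimethyl)silyl]oxy}methyl)-2,2-bis(2-methoxyethoxy)-2,5-dihydro-1,2-oxaaluminol-2-uide (five-membered O–Al–C=CH–CH2 ring) | [Na+].COCCO[Al-]1(OCCOC)OCC=C1CO[Si](C)(C)C(C)(C)C | intermediate
10 | (2Z)-4-{[tert-butyl(dimethyl)silyl]oxy}-3-iodobut-2-en-1-ol | OC/C=C(\I)CO[Si](C)(C)C(C)(C)C | intermediate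
11 | 9-[(3E)-4-methyl-6-(2,6,6-trimethylcyclohex-1-en-1-yl)hex-3-en-1-yl]-9-borabicyclo[3.3.1]nonane | CC1=C(CC/C(C)=C/CCB2C3CCCC2CCC3)C(C)(C)CCC1 | intermediate
12 | (2E,6E)-3-({[tert-butyl(dimethyl)silyl]oxy}methyl)-7-methyl-9-(2,6,6-trimethylcyclohex-1-en-1-yl)nona-2,6-dien-1-ol | CC1=C(CC/C(C)=C/CC/C(=C\CO)CO[Si](C)(C)C(C)(C)C)C(C)(C)CCC1 | intermediate
13 | (2E,6E)-3-({[tert-butyl(dimethyl)silyl]oxy}methyl)-7-methyl-9-(2,6,6-trimethylcyclohex-1-en-1-yl)nona-2,6-dien-1-yl methyl carbonate | CC1=C(CC/C(C)=C/CC/C(=C\COC(=O)OC)CO[Si](C)(C)C(C)(C)C)C(C)(C)CCC1 | intermediate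
14 | 1,3-dihydroxypropan-2-one (1,3-dihydroxyacetone) | OCC(=O)CO | starting material
15 | ethyl 4-hydroxy-3-(hydroxymethyl)but-2-enoate | CCOC(=O)C=C(CO)CO | intermediate
16 | 4-(hydroxymethyl)furan-2(5H)-one | O=C1OCC(CO)=C1 | intermediate
17 | 4-({[tert-butyl(dimethyl)silyl]oxy}methyl)furan-2(5H)-one | O=C1OCC(CO[Si](C)(C)C(C)(C)C)=C1 | intermediate
18 | 4-({[tert-butyl(dimethyl)silyl]oxy}methyl)-2-{[tri(propan-2-yl)silyl]oxy}furan | CC(C)[Si](Oc1cc(CO[Si](C)(C)C(C)(C)C)co1)(C(C)C)C(C)C | intermediate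
19 | (5S)-4-({[tert-butyl(dimethyl)silyl]oxy}methyl)-5-[(2E,6E)-3-({[tert-butyl(dimethyl)silyl]oxy}methyl)-7-methyl-9-(2,6,6-trimethylcyclohex-1-en-1-yl)nona-2,6-dien-1-yl]furan-2(5H)-one | CC1=C(CC/C(C)=C/CC/C(=C\C[C@@H]2OC(=O)C=C2CO[Si](C)(C)C(C)(C)C)CO[Si](C)(C)C(C)(C)C)C(C)(C)CCC1 | intermediate
20 | (5S)-4-(hydroxymethyl)-5-[(2E,6E)-3-(hydroxymethyl)-7-methyl-9-(2,6,6-trimethylcyclohex-1-en-1-yl)nona-2,6-dien-1-yl]furan-2(5H)-one | CC1=C(CC/C(C)=C/CC/C(=C\C[C@@H]2OC(=O)C=C2CO)CO)C(C)(C)CCC1 | target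

## Step count and risks

Total step count: 11.
Longest linear sequence: 6 steps (steps 1, 2, 5, 6, 10, 11 from 1; equally steps 3, 4, 5, 6, 10, 11 from 7).

Three steps most likely to fail:

1. Step 10 (the proposed new allylation). The risks are attack at C3 instead of C5, low enantioselectivity, and erosion of ee by enolisation of the product. The fallback uses known chemistry (Enders' chiral dihydroxyacetone equivalent), sets out from 12 and comes back at 19. Alcohol 12 is converted (MsCl, Et3N, CH2Cl2, −40 °C; then LiBr, THF) into the allylic bromide F1. Commercial 2,2-dimethyl-1,3-dioxan-5-one is condensed with SAMP to the SAMP hydrazone of the dioxanone F2. F2 is lithiated (t-BuLi, THF, −78 °C) and alkylated with F1 at −100 °C to give the alkylated hydrazone F3; the azaenolate model for this auxiliary gives the (4S) centre. Saturated aqueous oxalic acid/Et2O releases the (4S)-dioxanone F4 and the auxiliary. 1 M HCl in THF removes the acetonide and the silyl ether to give the trihydroxy ketone F5. TBSCl/imidazole (DMF, −20 °C) silylates only the two primary hydroxyls to give the bis-silylated α-hydroxy ketone F6. Ph3P=C=C=O (toluene, 80 °C) acylates the secondary hydroxyl and closes the butenolide by intramolecular Wittig reaction, giving 19.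

2. Step 5 (hydroboration/B-alkyl Suzuki coupling). The risks are slow boron-to-palladium transfer and protodeboronation with the hindered iodide. The fallback changes the nucleophile to zinc, sets out from 6 through the same borane 11, and comes back at 12. Borane 11 is oxidised (NaOH, H2O2) to the homoallylic alcohol F7 and converted (I2, PPh3, imidazole) into the iodide F8. Zinc insertion (Zn, LiCl, THF, 40 °C) gives the alkylzinc iodide F9. Negishi coupling of F9 with 10 (Pd(OAc)2, SPhos, THF, rt), which tolerates the free hydroxyl, gives 12 with retention of alkene geometry.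

3. Step 2 (one-pot carboalumination/vinylation; it also covers a poor step 1). The risks are incomplete carboalumination and a sluggish coupling with the volatile vinyl bromide. The fallback is a classical olefination sequence that sets out from 1 and comes back at 6. Horner–Wadsworth–Emmons reaction of 1 (NaH, (EtO)2P(O)CH2CO2Et, THF) gives, after chromatographic removal of the minor (Z)-isomer (about 4:1), the (E)-ester F10. (i-Bu)2AlH (CH2Cl2, −78 °C) reduces it to the allylic alcohol F11, and MnO2 (CH2Cl2) oxidises that to the enal F12. Wittig methylenation (Ph3PCH3Br, n-BuLi, THF, 0 °C) gives triene 6.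

## Further compounds

F1 | step 10 | (2E,6E)-1-bromo-3-({[tert-butyl(dimethyl)silyl]oxy}methyl)-7-methyl-9-(2,6,6-trimethylcyclohex-1-en-1-yl)nona-2,6-diene | CC1=C(CC/C(C)=C/CC/C(=C\CBr)CO[Si](C)(C)C(C)(C)C)C(C)(C)CCC1
F2 | step 10 | (2S)-N-(2,2-dimethyl-1,3-dioxan-5-ylidene)-2-(methoxymethyl)pyrrolidin-1-amine | CC1(C)OCC(=NN2CCC[C@H]2COC)CO1
F3 | step 10 | (2S)-N-{(4S)-4-[(2E,6E)-3-({[tert-butyl(dimethyl)silyl]oxy}methyl)-7-methyl-9-(2,6,6-trimethylcyclohex-1-en-1-yl)nona-2,6-dien-1-yl]-2,2-dimethyl-1,3-dioxan-5-ylidene}-2-(methoxymethyl)pyrrolidin-1-amine | CC1=C(CC/C(C)=C/CC/C(=C\C[C@@H]2OC(C)(C)OCC2=NN3CCC[C@H]3COC)CO[Si](C)(C)C(C)(C)C)C(C)(C)CCC1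
F4 | step 10 | (4S)-4-[(2E,6E)-3-({[tert-butyl(dimethyl)silyl]oxy}methyl)-7-methyl-9-(2,6,6-trimethylcyclohex-1-en-1-yl)nona-2,6-dien-1-yl]-2,2-dimethyl-1,3-dioxan-5-one | CC1=C(CC/C(C)=C/CC/C(=C\C[C@@H]2OC(C)(C)OCC2=O)CO[Si](C)(C)C(C)(C)C)C(C)(C)CCC1
F5 | step 10 | (3S,5E,9E)-1,3-dihydroxy-6-(hydroxymethyl)-10-methyl-12-(2,6,6-trimethylcyclohex-1-en-1-yl)dodeca-5,9-dien-2-one | CC1=C(CC/C(C)=C/CC/C(=C\C[C@H](O)C(=O)CO)CO)C(C)(C)CCC1
F6 | step 10 | (3S,5E,9E)-1-{[tert-butyl(dimethyl)silyl]oxy}-6-({[tert-butyl(dimethyl)silyl]oxy}methyl)-3-hydroxy-10-methyl-12-(2,6,6-trimethylcyclohex-1-en-1-yl)dodeca-5,9-dien-2-one | CC1=C(CC/C(C)=C/CC/C(=C\C[C@H](O)C(=O)CO[Si](C)(C)C(C)(C)C)CO[Si](C)(C)C(C)(C)C)C(C)(C)CCC1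
F7 | step 5 | (3E)-4-methyl-6-(2,6,6-trimethylcyclohex-1-en-1-yl)hex-3-en-1-ol | OCC/C=C(\C)CCC1=C(C)CCCC1(C)C
F8 | step 5 | 2-[(3E)-6-iodo-3-methylhex-3-en-1-yl]-1,3,3-trimethylcyclohex-1-ene | ICC/C=C(\C)CCC1=C(C)CCCC1(C)C
F9 | step 5 | iodo[(3E)-4-methyl-6-(2,6,6-trimethylcyclohex-1-en-1-yl)hex-3-en-1-yl]zinc | I[Zn]CC/C=C(\C)CCC1=C(C)CCCC1(C)C
F10 | step 2 | ethyl (2E)-3-methyl-5-(2,6,6-trimethylcyclohex-1-en-1-yl)pent-2-enoate | CCOC(=O)/C=C(\C)CCC1=C(C)CCCC1(C)C
F11 | step 2 | (2E)-3-methyl-5-(2,6,6-trimethylcyclohex-1-en-1-yl)pent-2-en-1-ol | OC/C=C(\C)CCC1=C(C)CCCC1(C)C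
F12 | step 2 | (2E)-3-methyl-5-(2,6,6-trimethylcyclohex-1-en-1-yl)pent-2-enal | O=C/C=C(\C)CCC1=C(C)CCCC1(C)C
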